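**Retrosynthetic overview**

1. The strategy rests on the ether oxygen O1 of ring C, which links the benzylic carbinol carbon C2 (bearing ring B) to the aromatic carbon C8a of ring A. Ring C is cut at O1–C8a to an open C2–C3–C4 chain with a free C2 hydroxyl and a C8a bromide, closed by intramolecular Pd-catalysed C–O coupling. C4 stays a carbinol (O3/O4 tied as a cis-acetonide) until after closure.
2. The acetonide alcohol comes from an erythro trans-epoxy alcohol: Ti-mediated benzoate opening at the benzylic oxirane carbon (inversion, sets C2), acetonide formation, benzoate removal. The epoxy alcohol comes from Sharpless kinetic-resolution epoxidation of the racemic (E)-1,3-diarylallyl alcohol (sets C3, selects C4).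
3. The allylic alcohol is cut at C3–C4 into the ring A 2-bromobenzaldehyde and the ring B (E)-alkenylzinc (hydrozirconation of the arylalkyne, Zr-to-Zn exchange).
4. Ring A aldehyde: 1-bromo-3,5-dimethoxybenzene by formylation, chelation-directed mono-demethylation, O-allylation/Claisen rearrangement, cross-metathesis to prenyl, MOM protection. Ring B alkyne: vanillin by MOM protection and alkyne homologation.
5. Ring order: rings A and B are bought as arenes; ring C is the only ring formed (step 14); then acetonide cleavage, oxidation at C4, MOM removal.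

Key step: step 14

Remark: flavanone locants (O1, C2, C3, C4, C4a, C5–C8, C8a; rings A, B, C) are used for open-chain intermediates too. ArA = 6-bromo-4-methoxy-2-(methoxymethoxy)-3-(3-methylbut-2-en-1-yl)phenyl; ArB = 3-methoxy-4-(methoxymethoxy)phenyl. 1-Bromo-3,5-dimethoxybenzene (the dimethyl ether of 5-bromoresorcinol) and vanillin are taken as commercial.

**Route**

Step 1
Reactants: 1 1-bromo-3,5-dimethoxybenzene
Product: 3 2-bromo-4,6-dimethoxybenzaldehyde, via aryliminium chloride 2 (not isolated)
Conditions: POCl3, DMF, 0 → 80 °C; then H2O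
Reagents that add atoms: N,N-dimethylformamide, CN(C)C=O; water, O
Why: Vilsmeier–Haack formylation, in which the chloroiminium ion should attack the carbon para to one methoxy group and ortho to the other (the carbon between the two methoxy groups is more crowded), and hydrolysis of iminium salt 2 releases the aldehyde.

Step 2
Reactants: 3 2-bromo-4,6-dimethoxybenzaldehyde
Product: 4 2-bromo-6-hydroxy-4-methoxybenzaldehyde
Conditions: BCl3 (1.1 equiv), CH2Cl2, −78 → 0 °C; then H2O
Reagents that add atoms: none
Why: Chelation-directed Lewis-acid ether cleavage, in which boron bridges the aldehyde oxygen and the ortho methoxy oxygen so that only this methyl ether should be cleaved and the para methoxy group kept.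

Step 3
Reactants: 4 2-bromo-6-hydroxy-4-methoxybenzaldehyde
Product: 5 2-(allyloxy)-6-bromo-4-methoxybenzaldehyde
Conditions: allyl bromide, K2CO3, DMF, 50 °C
Reagents that add atoms: allyl bromide, C=CCBr
Why: Williamson ether synthesis on the only free phenol.

Step 4
Reactants: 5 2-(allyloxy)-6-bromo-4-methoxybenzaldehyde
Product: 6 3-allyl-6-bromo-2-hydroxy-4-methoxybenzaldehyde
Conditions: N,N-diethylaniline, 190 °C
Reagents that add atoms: none
Why: Aromatic Claisen rearrangement, in which the allyl group can only migrate to the free ortho carbon between the two oxygens (the other ortho carbon carries the formyl group) and rearomatisation gives the hydrogen-bonded phenol.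

Step 5
Reactants: 6 3-allyl-6-bromo-2-hydroxy-4-methoxybenzaldehyde
Product: 7 6-bromo-2-hydroxy-4-methoxy-3-(3-methylbut-2-en-1-yl)benzaldehyde
Conditions: second-generation Grubbs catalyst (H2IMes)(PCy3)Cl2Ru=CHPh (3 mol %), 2-methyl-2-butene (excess), CH2Cl2, 40 °C
Reagents that add atoms: 2-methyl-2-butene, CC=C(C)C
Why: Olefin cross-metathesis of the terminal allyl group with excess 2-methyl-2-butene should turn allyl into prenyl and tolerates the phenol, the aldehyde and the aryl bromide.

Step 6
Reactants: 7 6-bromo-2-hydroxy-4-methoxy-3-(3-methylbut-2-en-1-yl)benzaldehyde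
Product: 8 6-bromo-4-methoxy-2-(methoxymethoxy)-3-(3-methylbut-2-en-1-yl)benzaldehyde
Conditions: NaH, MOMCl, DMF, 0 °C → rt
Reagents that add atoms: chloromethyl methyl ether, COCCl
Why: O-alkylation of the sodium phenoxide (MOM acetal protection), in which full deprotonation breaks the hydrogen bond to the aldehyde that would otherwise slow the hindered phenol.

Step 7
Reactants: 9 vanillin
Product: 10 3-methoxy-4-(methoxymethoxy)benzaldehyde
Conditions: MOMCl, K2CO3, acetone, rt
Reagents that add atoms: chloromethyl methyl ether, COCCl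
Why: Phenol O-alkylation (MOM protection) under mild base.

Step 8
Reactants: 10 3-methoxy-4-(methoxymethoxy)benzaldehyde
Product: 11 4-ethynyl-2-methoxy-1-(methoxymethoxy)benzene
Conditions: dimethyl (1-diazo-2-oxopropyl)phosphonate, K2CO3, MeOH, rt
Reagents that add atoms: dimethyl (1-diazo-2-oxopropyl)phosphonate, COP(=O)(OC)C(=[N+]=[N-])C(C)=O
Why: Seyferth–Gilbert homologation in its Ohira–Bestmann form, in which the diazomethylphosphonate anion made in the flask olefinates the aldehyde and loss of N2 followed by a 1,2-hydrogen shift gives the terminal alkyne under conditions that spare the MOM ether.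

Step 9
Reactants: 11 4-ethynyl-2-methoxy-1-(methoxymethoxy)benzene; 8 6-bromo-4-methoxy-2-(methoxymethoxy)-3-(3-methylbut-2-en-1-yl)benzaldehyde
Product: 14 racemic (E)-1-(ArA)-3-(ArB)prop-2-en-1-ol, via alkenylzirconocene chloride 12 (not isolated), via alkenyl(methyl)zinc 13 (not isolated)
Conditions: 11, Cp2Zr(H)Cl, CH2Cl2, rt; then Me2Zn, toluene, −65 °C; then 8, 0 °C; aq NH4Cl
Reagents that add atoms: none
Why: Syn-hydrozirconation of the terminal alkyne puts the metal on the terminal carbon and fixes the E geometry, Zr-to-Zn transmetalation gives an alkenylzinc that should add 1,2 to the aldehyde without touching the aryl bromide, and the new carbinol centre forms as a racemate that step 10 resolves.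

Step 10
Reactants: 14 racemic (E)-1-(ArA)-3-(ArB)prop-2-en-1-ol
Product: 15 (S)-(ArA)[(2S,3S)-3-(ArB)oxiran-2-yl]methanol
Conditions: Ti(OtBu)4 (20 mol %), L-(+)-diisopropyl tartrate (28 mol %), tBuOOH (0.6 equiv), 4 Å MS, CH2Cl2, −20 °C
Reagents that add atoms: tert-butyl hydroperoxide, CC(C)(C)OO
Why: Sharpless asymmetric epoxidation run as a kinetic resolution, in which the titanium–L-(+)-tartrate template should epoxidise only the (R)-enantiomer of 14 on the face that gives the (2S,3S)-oxirane erythro to the carbinol, so the C3–O bond of the target is set here, C4 is selected, and (S)-14 is left behind; tert-butoxide ligands limit alkoxide opening of the electron-rich aryl oxirane.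

Step 11
Reactants: 15 (S)-(ArA)[(2S,3S)-3-(ArB)oxiran-2-yl]methanol
Product: 16 (1R,2S,3S)-3-(ArA)-2,3-dihydroxy-1-(ArB)propyl benzoate
Conditions: PhCO2H (1.5 equiv), Ti(OiPr)4 (1.5 equiv), CH2Cl2, 0 °C → rt
Reagents that add atoms: benzoic acid, OC(=O)c1ccccc1
Why: Titanium-mediated nucleophilic opening of a 2,3-epoxy alcohol, in which the titanium-bound epoxy alkoxide directs benzoate to the distal oxirane carbon (benzylic to ring B, the future C2) with inversion, setting C2 anti to the untouched C3–O bond.

Step 12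
Reactants: 16 (1R,2S,3S)-3-(ArA)-2,3-dihydroxy-1-(ArB)propyl benzoate
Product: 17 (R)-[(4S,5S)-5-(ArA)-2,2-dimethyl-1,3-dioxolan-4-yl](ArB)methyl benzoate
Conditions: 2-methoxypropene, PPTS (cat.), CH2Cl2, 0 °C
Reagents that add atoms: 2-methoxypropene, COC(C)=C
Why: Acid-catalysed ketalisation of the vicinal diol, in which the benzoate blocks the C2 oxygen so that only the cis-dioxolane across O3 and O4 can form, under acid mild enough to avoid benzylic ionisation.

Step 13
Reactants: 17 (R)-[(4S,5S)-5-(ArA)-2,2-dimethyl-1,3-dioxolan-4-yl](ArB)methyl benzoate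
Product: 18 (R)-[(4R,5S)-5-(ArA)-2,2-dimethyl-1,3-dioxolan-4-yl](ArB)methanol
Conditions: K2CO3, MeOH, rt
Reagents that add atoms: none
Why: Base-catalysed methanolysis at the acyl carbon frees the benzylic C2 hydroxyl with retention (the change of descriptor at dioxolane C4 is a priority effect only).

Step 14
Reactants: 18 (R)-[(4R,5S)-5-(ArA)-2,2-dimethyl-1,3-dioxolan-4-yl](ArB)methanol
Product: 19 cis-fused 3,4-O-isopropylidene acetal of (2R,3S,4S)-7-methoxy-2-[3-methoxy-4-(methoxymethoxy)phenyl]-5-(methoxymethoxy)-6-(3-methylbut-2-en-1-yl)chromane-3,4-diol (2,3-trans-3,4-cis)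
Conditions: Pd(OAc)2 (5 mol %), 2-(di-tert-butylphosphino)-1,1'-binaphthyl (6 mol %), Cs2CO3 (1.5 equiv), toluene, 80 °C
Reagents that add atoms: none
Why: Zerovalent palladium formed in the flask inserts into the C8a–Br bond, the C2 hydroxyl is deprotonated by Cs2CO3 and displaces bromide on divalent palladium to give a seven-membered oxapalladacycle, and C–O reductive elimination forms the O1–C8a bond. The closest known reaction type is the Buchwald–Hartwig intramolecular etherification of 2-haloaryl-substituted alcohols to chromans with bulky di-tert-butyl(biaryl)phosphines. Ring C closes as a six-membered ring by aryl–oxygen bond formation (formally 6-exo attack of the C2 oxygen on C8a), cis-fused to the dioxolane. No new stereocentre is formed, and C2 and C3 should keep their configuration because no bond to either carbon is made or broken. The step needs reductive elimination to outrun beta-hydride elimination of the benzylic alkoxide, which the bulky electron-rich phosphine and the favourable ring size should secure. It also needs the C2 oxygen to be the only one that reaches palladium, which the acetonide on O3 and O4 ensures, and keeping C4 as a carbinol removes the retro-aldol and elimination paths of a beta-hydroxy ketone under base.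

Step 15
Reactants: 19 cis-fused 3,4-O-isopropylidene acetal
Product: 20 (2R,3S,4S)-7-methoxy-2-[3-methoxy-4-(methoxymethoxy)phenyl]-5-(methoxymethoxy)-6-(3-methylbut-2-en-1-yl)chromane-3,4-diol
Conditions: AcOH/H2O/THF (3:1:1), 40 °C
Reagents that add atoms: none
Why: Acid-catalysed ketal hydrolysis in weak aqueous acid should remove the isopropylidene group while the aryl MOM ethers and the prenyl group persist, and any ionisation at C4 is harmless because water recaptures the cation and C4 is oxidised next.

Step 16
Reactants: 20 (2R,3S,4S)-chromane-3,4-diol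
Product: 21 (2R,3R)-3-hydroxy-7-methoxy-2-[3-methoxy-4-(methoxymethoxy)phenyl]-5-(methoxymethoxy)-6-(3-methylbut-2-en-1-yl)chroman-4-one
Conditions: activated MnO2 (15 equiv), CH2Cl2, rt
Reagents that add atoms: none
Why: Chemoselective oxidation of a benzylic alcohol, in which the C4 carbinol on electron-rich ring A should be oxidised while the non-benzylic C3 hydroxyl is left, and C2 and C3 are not touched.

Step 17
Reactants: 21 (2R,3R)-bis-MOM dihydroflavonol
Product: 22 (2R,3R)-3,5-dihydroxy-2-(4-hydroxy-3-methoxyphenyl)-7-methoxy-6-(3-methylbut-2-en-1-yl)chroman-4-one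
Conditions: HCl (3 M aq), MeOH, 40 °C
Reagents that add atoms: none
Why: Acid-catalysed acetal cleavage of both aryl MOM ethers (the C5 ether is helped by the hydrogen bond to the C4 carbonyl) under conditions mild enough to spare the prenyl group and the 2,3-trans ketol.

**Compound list**

1 | 1-bromo-3,5-dimethoxybenzene | COc1cc(Br)cc(OC)c1 | starting material
2 | N-[(2-bromo-4,6-dimethoxyphenyl)methylidene]-N-methylmethanaminium chloride (not isolated) | COc1cc(Br)c(C=[N+](C)C)c(OC)c1.[Cl-] | intermediate
3 | 2-bromo-4,6-dimethoxybenzaldehyde | COc1cc(Br)c(C=O)c(OC)c1 | intermediate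
4 | 2-bromo-6-hydroxy-4-methoxybenzaldehyde | COc1cc(O)c(C=O)c(Br)c1 | intermediate
5 | 2-(allyloxy)-6-bromo-4-methoxybenzaldehyde | C=CCOc1cc(OC)cc(Br)c1C=O | intermediate
6 | 3-allyl-6-bromo-2-hydroxy-4-methoxybenzaldehyde | C=CCc1c(OC)cc(Br)c(C=O)c1O | intermediate
7 | 6-bromo-2-hydroxy-4-methoxy-3-(3-methylbut-2-en-1-yl)benzaldehyde | CC(C)=CCc1c(OC)cc(Br)c(C=O)c1O | intermediate
8 | 6-bromo-4-methoxy-2-(methoxymethoxy)-3-(3-methylbut-2-en-1-yl)benzaldehyde | COCOc1c(CC=C(C)C)c(OC)cc(Br)c1C=O | intermediate
9 | vanillin (4-hydroxy-3-methoxybenzaldehyde) | COc1cc(C=O)ccc1O | starting material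
10 | 3-methoxy-4-(methoxymethoxy)benzaldehyde | COCOc1ccc(C=O)cc1OC | intermediate
11 | 4-ethynyl-2-methoxy-1-(methoxymethoxy)benzene | COCOc1ccc(C#C)cc1OC | intermediate
12 | chlorobis(cyclopentadienyl)[(E)-2-(ArB)ethenyl]zirconium (not isolated) | COCOc1ccc(/C=C/[Zr](Cl)(C2C=CC=C2)C2C=CC=C2)cc1OC | intermediate
13 | methyl[(E)-2-(ArB)ethenyl]zinc (not isolated) | COCOc1ccc(/C=C/[Zn]C)cc1OC | intermediate
14 | racemic (E)-1-(ArA)-3-(ArB)prop-2-en-1-ol | COCOc1ccc(/C=C/C(O)c2c(Br)cc(OC)c(CC=C(C)C)c2OCOC)cc1OC | intermediate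
15 | (S)-(ArA)[(2S,3S)-3-(ArB)oxiran-2-yl]methanol | COc1cc([C@@H]2O[C@H]2[C@@H](O)c3c(Br)cc(OC)c(CC=C(C)C)c3OCOC)ccc1OCOC | intermediate
16 | (1R,2S,3S)-3-(ArA)-2,3-dihydroxy-1-(ArB)propyl benzoate | COc1cc([C@@H](OC(=O)c2ccccc2)[C@@H](O)[C@@H](O)c3c(Br)cc(OC)c(CC=C(C)C)c3OCOC)ccc1OCOC | intermediate
17 | (R)-[(4S,5S)-5-(ArA)-2,2-dimethyl-1,3-dioxolan-4-yl](ArB)methyl benzoate | COc1cc([C@@H](OC(=O)c2ccccc2)[C@H]3OC(C)(C)O[C@H]3c4c(Br)cc(OC)c(CC=C(C)C)c4OCOC)ccc1OCOC | intermediate
18 | (R)-[(4R,5S)-5-(ArA)-2,2-dimethyl-1,3-dioxolan-4-yl](ArB)methanol | COc1cc([C@@H](O)[C@H]2OC(C)(C)O[C@H]2c3c(Br)cc(OC)c(CC=C(C)C)c3OCOC)ccc1OCOC | intermediate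
19 | cis-fused 3,4-O-isopropylidene acetal of (2R,3S,4S)-7-methoxy-2-[3-methoxy-4-(methoxymethoxy)phenyl]-5-(methoxymethoxy)-6-(3-methylbut-2-en-1-yl)chromane-3,4-diol | COc1cc([C@H]2Oc3cc(OC)c(CC=C(C)C)c(OCOC)c3[C@@H]4OC(C)(C)O[C@H]24)ccc1OCOC | intermediate
20 | (2R,3S,4S)-7-methoxy-2-[3-methoxy-4-(methoxymethoxy)phenyl]-5-(methoxymethoxy)-6-(3-methylbut-2-en-1-yl)chromane-3,4-diol | COc1cc([C@H]2Oc3cc(OC)c(CC=C(C)C)c(OCOC)c3[C@H](O)[C@@H]2O)ccc1OCOC | intermediate
21 | (2R,3R)-3-hydroxy-7-methoxy-2-[3-methoxy-4-(methoxymethoxy)phenyl]-5-(methoxymethoxy)-6-(3-methylbut-2-en-1-yl)chroman-4-one | COc1cc([C@H]2Oc3cc(OC)c(CC=C(C)C)c(OCOC)c3C(=O)[C@@H]2O)ccc1OCOC | intermediate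
22 | (2R,3R)-3,5-dihydroxy-2-(4-hydroxy-3-methoxyphenyl)-7-methoxy-6-(3-methylbut-2-en-1-yl)chroman-4-one | COc1cc([C@H]2Oc3cc(OC)c(CC=C(C)C)c(O)c3C(=O)[C@@H]2O)ccc1O | target

Total steps: 17. Longest linear sequence: 15 steps (steps 1–6 and 9–17).

**Steps most likely to fail**

Step 14. Beta-hydride elimination from the palladium benzylic alkoxide, which gives the aryl ketone and the debrominated arene, may outrun C–O reductive elimination, or oxidative addition may stall at the ortho-substituted bromide. The fallback changes metal and halide. It sets out from 18: aromatic Finkelstein exchange (NaI, CuI, trans-N,N'-dimethylcyclohexane-1,2-diamine, dioxane, 110 °C) should give the aryl iodide (R)-[(4R,5S)-5-[6-iodo-4-methoxy-2-(methoxymethoxy)-3-(3-methylbut-2-en-1-yl)phenyl]-2,2-dimethyl-1,3-dioxolan-4-yl](ArB)methanol F1. Ullmann-type intramolecular etherification (CuI, 3,4,7,8-tetramethyl-1,10-phenanthroline, Cs2CO3, toluene, 110 °C), in which the copper alkoxide has no easy beta-hydride path, should then close ring C and rejoin the route at 19.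

Step 16. Oxidative glycol cleavage of the cis-3,4-diol on the MnO2 surface may compete, or the oxidation may be slow because the C4–H bond is pseudo-equatorial and poorly aligned with ring A. The fallback separates the two hydroxyls first. It sets out from 20: silylation of the more accessible equatorial C3 hydroxyl (TESCl, imidazole, DMF, −20 °C) should give the (2R,3S,4S)-3-(triethylsilyloxy)chroman-4-ol F2. Dess–Martin periodinane (NaHCO3, CH2Cl2, rt) then oxidises the only free hydroxyl to the (2R,3R)-3-(triethylsilyloxy)chroman-4-one F3. The acidic methanol of step 17 removes the silyl ether together with both MOM groups, so the route is rejoined at 22.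

Step 11. The oxirane carbon next to the 4-alkoxyaryl ring may open through an ion pair, so that benzoate is delivered in part to the front face and the configuration at C2 is eroded. The fallback sets C2 by reduction instead of substitution. It sets out from 18 as steps 12 and 13 would then deliver it, mixed with its carbinol epimer (S)-[(4R,5S)-5-(ArA)-2,2-dimethyl-1,3-dioxolan-4-yl](ArB)methanol F4. Dess–Martin oxidation converges both epimers on the ketone [(4S,5S)-5-(ArA)-2,2-dimethyl-1,3-dioxolan-4-yl](ArB)methanone F5. Chelation-controlled reduction with Zn(BH4)2 (Et2O, −30 °C; Cram chelate between the carbonyl oxygen and the dioxolane oxygen on C3, hydride from the face away from the dioxolane C5 substituent) should return the anti alcohol 18 as a single diastereomer.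

**Further compounds**

F1 | step 14 | (R)-[(4R,5S)-5-[6-iodo-4-methoxy-2-(methoxymethoxy)-3-(3-methylbut-2-en-1-yl)phenyl]-2,2-dimethyl-1,3-dioxolan-4-yl][3-methoxy-4-(methoxymethoxy)phenyl]methanol | COc1cc([C@@H](O)[C@H]2OC(C)(C)O[C@H]2c3c(I)cc(OC)c(CC=C(C)C)c3OCOC)ccc1OCOC
F2 | step 16 | (2R,3S,4S)-7-methoxy-2-[3-methoxy-4-(methoxymethoxy)phenyl]-5-(methoxymethoxy)-6-(3-methylbut-2-en-1-yl)-3-(triethylsilyloxy)chroman-4-ol | COc1cc([C@H]2Oc3cc(OC)c(CC=C(C)C)c(OCOC)c3[C@H](O)[C@@H]2O[Si](CC)(CC)CC)ccc1OCOC
F3 | step 16 | (2R,3R)-7-methoxy-2-[3-methoxy-4-(methoxymethoxy)phenyl]-5-(methoxymethoxy)-6-(3-methylbut-2-en-1-yl)-3-(triethylsilyloxy)chroman-4-one | COc1cc([C@H]2Oc3cc(OC)c(CC=C(C)C)c(OCOC)c3C(=O)[C@@H]2O[Si](CC)(CC)CC)ccc1OCOC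
F4 | step 11 | (S)-[(4R,5S)-5-(ArA)-2,2-dimethyl-1,3-dioxolan-4-yl](ArB)methanol | COc1cc([C@H](O)[C@H]2OC(C)(C)O[C@H]2c3c(Br)cc(OC)c(CC=C(C)C)c3OCOC)ccc1OCOC
F5 | step 11 | [(4S,5S)-5-(ArA)-2,2-dimethyl-1,3-dioxolan-4-yl](ArB)methanone | COc1cc(C(=O)[C@H]2OC(C)(C)O[C@H]2c3c(Br)cc(OC)c(CC=C(C)C)c3OCOC)ccc1OCOC
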